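**Plan**

- Retrosynthesis: cut the C6–alkenyl bond (Suzuki–Miyaura), the two C–CH3 bonds of the carbinol (ester + MeMgBr) and the pyranone O1–C2 bond (cyclodehydration of an o-hydroxyaryl 1,3-diketone). Then cut the chromone C2–C3 bond and the oxepine CH2–CH(O) bond while reconnecting chromone C2 to the O-bearing carbon.
- This last operation contracts the oxepine (O2′, CH(O), CH2, C3, C2, C1′, C2′) to the furanone ring of a 3-oxo-2,3-dihydrobenzofuran-2-carboxylate and releases the CH2–C3 unit as the two alkyne carbons of an A-ring aryl ethynyl ketone.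
- Enabling feature: the O-bearing oxepine carbon carries a carboxyl-level substituent (C(CH3)2OH from CO2R) and lies 1,4 to the ketone-level chromone C2, with the A-ring acyl carbon (C4=O) on C3 between them. This is the pattern left when an acyl alkyne is inserted into the C(α)–C(=O) bond of a cyclic β-keto ester.
- Forward: B-ring benzofuranol ester 4 and A-ring ynone 9 are made separately. The furanone ring is then expanded to the oxepine (5 → 7) with formation of the 1,3-diketone, acid closes the pyranone ring, and hydrogenation, Grignard addition and late C6 alkenylation follow.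
- Stereochemistry: the single (R) centre comes from catalyst-controlled asymmetric hydrogenation of the cyclic (Z)-α-aryloxyacrylic acid 12. The E-alkene comes from the (E)-alkenylboronate with retention.

Key step: step 6

Remark: the target stereocentre is (R) (CIP order O > C(CH3)2OH > CH2 > H); compounds 1, 2, 5 and 19 are taken as commercially available; 10 and 11 are drawn as single tautomers.

**Route**

Step 1
Reactants: 1 methyl 4-(benzyloxy)-2-hydroxybenzoate; 2 tert-butyl bromoacetate
Product: 4 tert-butyl 6-(benzyloxy)-3-hydroxy-1-benzofuran-2-carboxylate, via aryloxyacetate diester 3 (not isolated)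
Conditions: K2CO3, DMF, 60 °C; then t-BuOK, THF, 0 °C → rt; 1 M HCl
Reagents that add atoms: none
Why: Williamson O-alkylation of the salicylate phenol followed by Dieckmann condensation of the aryloxyacetate α-carbanion onto the neighbouring methyl ester is the standard entry to 3-hydroxybenzofuran-2-carboxylates, and the tert-butyl ester is not transesterified by tert-butoxide.

Step 2
Reactants: 5 5-methoxybenzene-1,3-diol
Product: 6 1-methoxy-3,5-bis(methoxymethoxy)benzene
Conditions: MOMCl, i-Pr2NEt, CH2Cl2, 0 °C → rt
Reagents that add atoms: chloromethyl methyl ether (MOMCl), COCCl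
Why: Both phenols are converted into MOM acetals, which later act as ortho-directing groups and as acid-labile masks of the two hydroxyls needed for chromone closure.

Step 3
Reactants: 6 1-methoxy-3,5-bis(methoxymethoxy)benzene
Product: 7 4-methoxy-2,6-bis(methoxymethoxy)benzaldehyde
Conditions: n-BuLi, TMEDA, THF, 0 °C; DMF, −78 °C → rt; aq. NH4Cl
Reagents that add atoms: N,N-dimethylformamide, CN(C)C=O
Why: Directed ortho-metalation should occur at the position flanked by the two MOM ethers (cooperative chelation), and the aryllithium is formylated by DMF.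

Step 4
Reactants: 7 4-methoxy-2,6-bis(methoxymethoxy)benzaldehyde
Product: 8 rac-1-[4-methoxy-2,6-bis(methoxymethoxy)phenyl]prop-2-yn-1-ol
Conditions: HC≡CMgBr, THF, 0 °C; aq. NH4Cl
Reagents that add atoms: ethynylmagnesium bromide, C#C[Mg]Br
Why: 1,2-Addition of the alkynyl Grignard reagent to the aldehyde gives the racemic propargylic alcohol, whose stereocentre is removed in the next step.

Step 5
Reactants: 8 rac-1-[4-methoxy-2,6-bis(methoxymethoxy)phenyl]prop-2-yn-1-ol
Product: 9 1-[4-methoxy-2,6-bis(methoxymethoxy)phenyl]prop-2-yn-1-one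
Conditions: activated MnO2, CH2Cl2, rt
Reagents that add atoms: none
Why: Activated MnO2 oxidises benzylic propargylic alcohols to ynones under neutral conditions that leave the MOM acetals intact.

Step 6
Reactants: 4 tert-butyl 6-(benzyloxy)-3-hydroxy-1-benzofuran-2-carboxylate; 9 1-[4-methoxy-2,6-bis(methoxymethoxy)phenyl]prop-2-yn-1-one
Product: 11 tert-butyl 8-(benzyloxy)-4-[4-methoxy-2,6-bis(methoxymethoxy)benzoyl]-5-oxo-4,5-dihydro-1-benzoxepine-2-carboxylate, via cyclobutene-fused alkoxide 10 (not isolated)
Conditions: NaH (1.05 equiv), THF, 0 °C; slow addition of 9, 0 °C → rt; 1 M HCl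
Reagents that add atoms: none
Why: The sodium enolate of 4 adds through C2 to the unsubstituted alkyne terminus of 9 (Michael addition), the resulting vinyl anion (allenolate) closes onto the adjacent C3 ketone (4-exo-trig aldol) to give the cyclobutene-fused alkoxide 10, and strain-driven retro-aldol cleavage of the former C2–C3 bond opens the bicyclo[3.2.0] system to the seven-membered ring as a delocalised β-diketonate. The closest known reaction type is the base-mediated two-carbon ring expansion of cyclic and hetero-fused β-keto esters with acetylenic esters, a formal insertion of an activated alkyne into the C(α)–C(=O) bond, here run with an aryl ethynyl ketone as the alkyne. The oxepine is therefore not closed by cyclisation but arises by two-atom expansion of the furanone ring (5 → 7), the only ring closure being the transient 4-exo-trig aldol. No stereocentre has to be controlled, because the two centres of 10 are racemic and both become sp2 or enolisable in 11. The step needs C- rather than O-attack of the ambident enolate, which the sodium chelate between enolate oxygen and ester and the soft ynone acceptor should secure, and it needs the aroyl-bearing carbon to end up on the former ketone carbon, which follows from attack at the unsubstituted alkyne terminus. Stoichiometric NaH and slow addition of 9 keep proton donors away, so that the vinyl anion should cyclise instead of being quenched to the open Michael adduct.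

Step 7
Reactants: 11 tert-butyl 8-(benzyloxy)-4-[4-methoxy-2,6-bis(methoxymethoxy)benzoyl]-5-oxo-4,5-dihydro-1-benzoxepine-2-carboxylate
Product: 12 oxepine-fused flavone acrylic acid (4′-benzyloxy-5-hydroxy-7-methoxyflavone with C3 joined to O2′ by CH=C(CO2H))
Conditions: TFA/CH2Cl2 (1:2), H2O (5 equiv), rt → 40 °C
Reagents that add atoms: none
Why: Acid removes both MOM acetals and the tert-butyl ester, and the liberated o-hydroxyaryl 1,3-diketone cyclodehydrates (phenol addition to the B-ring ketone, then loss of water) to the chromone; since the two A-ring hydroxyls are equivalent, only the 5-hydroxy-7-methoxy pattern can result.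

Step 8
Reactants: 12 oxepine-fused flavone acrylic acid
Product: 13 (R)-dihydro acid (bridge C3–CH2–CH(CO2H)–O2′)
Conditions: H2 (6 atm), chiral spiro phosphine–oxazoline Ir(cod) BArF catalyst (1 mol %), Et3N (0.5 equiv), MeOH, rt
Reagents that add atoms: none
Why: Carboxylate-directed iridium-catalysed asymmetric hydrogenation of (Z)-α-aryloxy-α,β-unsaturated acids is a known reaction type in which the chiral ligand controls the face of hydrogen delivery; the ligand antipode is chosen to give the (R)-acid, and the tetrasubstituted chromone double bond and the benzyl ether should not be reduced.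

Step 9
Reactants: 13 (R)-dihydro acid
Product: 14 (R)-methyl ester (bridge C3–CH2–CH(CO2CH3)–O2′)
Conditions: TMSCHN2, PhMe/MeOH (4:1), 0 °C
Reagents that add atoms: trimethylsilyldiazomethane, C[Si](C)(C)C=[N+]=[N-]
Why: Trimethylsilyldiazomethane methylates the carboxylic acid under neutral conditions, which should neither epimerise the α-centre nor methylate the hydrogen-bonded 5-hydroxyl.

Step 10
Reactants: 14 (R)-methyl ester
Product: 15 (R)-tertiary alcohol (bridge C3–CH2–CH[C(CH3)2OH]–O2′ with 4′-OBn)
Conditions: MeMgBr (5 equiv), THF, −40 → 0 °C; aq. NH4Cl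
Reagents that add atoms: methylmagnesium bromide, C[Mg]Br
Why: Double Grignard addition to the ester gives the tertiary alcohol; the first equivalent deprotonates the 5-hydroxyl so that the chelated magnesium phenoxide deactivates the chromone carbonyl, and the low temperature limits enolisation of the α-aryloxy ester so that the (R)-centre is retained.

Step 11
Reactants: 15 (R)-tertiary alcohol
Product: 16 4′-phenol (6-desalkenyl target)
Conditions: H2 (1 atm), 10% Pd/C, EtOAc/EtOH, rt
Reagents that add atoms: none
Why: Hydrogenolysis removes the benzyl ether before any reducible alkene is present, and the tetrasubstituted chromone double bond is inert under these conditions.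

Step 12
Reactants: 16 4′-phenol
Product: 17 4′-O-acetate
Conditions: Ac2O (1.1 equiv), pyridine, CH2Cl2, 0 °C
Reagents that add atoms: acetic anhydride, CC(=O)OC(C)=O
Why: The free 4′-phenol is acetylated selectively because the 5-hydroxyl is hydrogen-bonded to the C4 carbonyl and the tertiary alcohol is hindered, and the acetate lowers the nucleophilicity of the B ring for the next step.

Step 13
Reactants: 17 4′-O-acetate
Product: 18 6-iodo-4′-O-acetate
Conditions: BnMe3N+ ICl2− (1.05 equiv), CaCO3, CH2Cl2/MeOH (5:2), rt
Reagents that add atoms: benzyltrimethylammonium dichloroiodate, C[N+](C)(C)Cc1ccccc1.Cl[I-]Cl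
Why: Electrophilic iodination of 5-hydroxy-7-alkoxyflavones with the dichloroiodate salt is directed to C6, ortho to the free 5-hydroxyl and to the 7-methoxy group, while the acetylated B ring is deactivated.

Step 14
Reactants: 18 6-iodo-4′-O-acetate; 19 (E)-4,4,5,5-tetramethyl-2-(3-methylbut-1-en-1-yl)-1,3,2-dioxaborolane
Product: 21 target flavone CNP0216454.1, via 4′-O-acetyl coupling product 20 (not isolated)
Conditions: Pd(dppf)Cl2 (5 mol %), K2CO3, dioxane/H2O (4:1), 80 °C; then MeOH, rt
Reagents that add atoms: none
Why: Suzuki–Miyaura coupling of the aryl iodide with the (E)-alkenylboronate proceeds with retention of alkene geometry, and the aqueous carbonate then cleaves the phenolic acetate to release the target.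

**Compound list**

1 | methyl 4-(benzyloxy)-2-hydroxybenzoate | COC(=O)c1ccc(OCc2ccccc2)cc1O | starting material
2 | tert-butyl bromoacetate | CC(C)(C)OC(=O)CBr | starting material
3 | methyl 4-(benzyloxy)-2-(2-tert-butoxy-2-oxoethoxy)benzoate | COC(=O)c1ccc(OCc2ccccc2)cc1OCC(=O)OC(C)(C)C | intermediate (not isolated)
4 | tert-butyl 6-(benzyloxy)-3-hydroxy-1-benzofuran-2-carboxylate (enol of the 3-oxo-2,3-dihydro β-keto ester) | CC(C)(C)OC(=O)c1oc2cc(OCc3ccccc3)ccc2c1O | intermediate
5 | 5-methoxybenzene-1,3-diol | COc1cc(O)cc(O)c1 | starting material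
6 | 1-methoxy-3,5-bis(methoxymethoxy)benzene | COCOc1cc(OC)cc(OCOC)c1 | intermediate
7 | 4-methoxy-2,6-bis(methoxymethoxy)benzaldehyde | COCOc1cc(OC)cc(OCOC)c1C=O | intermediate
8 | rac-1-[4-methoxy-2,6-bis(methoxymethoxy)phenyl]prop-2-yn-1-ol | COCOc1cc(OC)cc(OCOC)c1C(O)C#C | intermediate
9 | 1-[4-methoxy-2,6-bis(methoxymethoxy)phenyl]prop-2-yn-1-one | COCOc1cc(OC)cc(OCOC)c1C(=O)C#C | intermediate
10 | cyclobutene-fused alkoxide: cis-fused cyclobuta[b]benzofuran built from C2 and C3 of 4 and the two alkyne carbons of 9, with CO2t-Bu on the O-bearing fusion carbon, O− on the other fusion carbon and the aroyl group on the adjacent alkene carbon (racemic, shown as the alcohol) | CC(C)(C)OC(=O)C12Oc3cc(OCc4ccccc4)ccc3C1(O)C(C(=O)c1c(OCOC)cc(OC)cc1OCOC)=C2 | intermediate (not isolated)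
11 | tert-butyl 8-(benzyloxy)-4-[4-methoxy-2,6-bis(methoxymethoxy)benzoyl]-5-oxo-4,5-dihydro-1-benzoxepine-2-carboxylate (diketo tautomer, C4 enolisable) | CC(C)(C)OC(=O)C1=CC(C(=O)c2c(OCOC)cc(OC)cc2OCOC)C(=O)c2ccc(OCc3ccccc3)cc2O1 | intermediate
12 | oxepine-fused flavone acrylic acid: 4′-benzyloxy-5-hydroxy-7-methoxyflavone with C3 joined to O2′ by CH=C(CO2H), CH on C3 | OC(=O)C1=Cc2c(oc3cc(OC)cc(O)c3c2=O)-c2ccc(OCc3ccccc3)cc2O1 | intermediate
13 | (R)-dihydro acid: bridge C3–CH2–CH(CO2H)–O2′, (R) at the O-bearing carbon | COc1cc2oc3c(c(=O)c2c(O)c1)C[C@H](C(=O)O)Oc1cc(OCc2ccccc2)ccc1-3 | intermediate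
14 | (R)-methyl ester of 13 | COc1cc2oc3c(c(=O)c2c(O)c1)C[C@H](C(=O)OC)Oc1cc(OCc2ccccc2)ccc1-3 | intermediate
15 | (R)-tertiary alcohol: bridge C3–CH2–CH[C(CH3)2OH]–O2′, 4′-OBn | COc1cc2oc3c(c(=O)c2c(O)c1)C[C@H](C(C)(C)O)Oc1cc(OCc2ccccc2)ccc1-3 | intermediate
16 | (R)-4′-phenol (6-desalkenyl target) | COc1cc2oc3c(c(=O)c2c(O)c1)C[C@H](C(C)(C)O)Oc1cc(O)ccc1-3 | intermediate
17 | (R)-4′-O-acetate of 16 | COc1cc2oc3c(c(=O)c2c(O)c1)C[C@H](C(C)(C)O)Oc1cc(OC(C)=O)ccc1-3 | intermediate
18 | (R)-6-iodo-4′-O-acetate | COc1cc2oc3c(c(=O)c2c(O)c1I)C[C@H](C(C)(C)O)Oc1cc(OC(C)=O)ccc1-3 | intermediate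
19 | (E)-4,4,5,5-tetramethyl-2-(3-methylbut-1-en-1-yl)-1,3,2-dioxaborolane | CC(C)/C=C/B1OC(C)(C)C(C)(C)O1 | starting material
20 | (R)-4′-O-acetyl target | COc1cc2oc3c(c(=O)c2c(O)c1/C=C/C(C)C)C[C@H](C(C)(C)O)Oc1cc(OC(C)=O)ccc1-3 | intermediate (not isolated)
21 | CNP0216454.1, (R) | COc1cc2oc3c(c(=O)c2c(O)c1/C=C/C(C)C)C[C@H](C(C)(C)O)Oc1cc(O)ccc1-3 | target

**Step count and risks**

Total steps: 14. Longest linear sequence: 13 (steps 2–5, then 6–14, from 5-methoxybenzene-1,3-diol).

Step 6 is the most likely to fail. The vinyl anion may be protonated before it closes onto the ketone, giving only the open Michael adduct; the ambident enolate may attack through oxygen; or the terminal ynone may oligomerise. The fallback sets out from 4 (and from 7 for the acyl donor) and returns at 11. It runs the same ring expansion with the acetylenic-ester partner for which this reaction type is documented and attaches the A ring afterwards by classical enolate acylation. The sodium enolate of 4 and allyl propiolate should give 4-allyl 2-tert-butyl 8-(benzyloxy)-5-oxo-4,5-dihydro-1-benzoxepine-2,4-dicarboxylate F1. Pd(PPh3)4/morpholine deallylation with loss of CO2 from the β-keto acid should give tert-butyl 8-(benzyloxy)-5-oxo-4,5-dihydro-1-benzoxepine-2-carboxylate F2. Pinnick oxidation of 7 gives 4-methoxy-2,6-bis(methoxymethoxy)benzoic acid F3, which carbonyldiimidazole converts into the acyl imidazolide F4. C-acylation of the lithium dienolate of F2 (LiHMDS, 2.2 equiv, THF, −78 °C) with F4 at the α-carbon should give 11.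

Step 8 is the second risk: facial selectivity may be insufficient, or turnover slow, on the ring-constrained, chromone-conjugated acrylic acid. The fallback sets out from 12 and returns at 13 by resolution instead of asymmetric catalysis. Hydrogenation with an achiral cationic rhodium bisphosphine catalyst (H2, MeOH, Et3N) should give the racemic dihydro acid F5. Crystallisation with 1-phenylethylamine (whichever enantiomer gives the less soluble salt of the (R)-acid) should give the diastereomeric salt F6, and acidification returns 13. The (S)-acid F7 stays in the mother liquor.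

Step 13 is the third risk: iodination may compete on the electron-rich B ring or at C8. The fallback sets out from 16 and returns at 21, forming the C6–C bond by phenol-directed formylation and olefination instead of halogenation and cross-coupling. Pivaloyl chloride/pyridine at 0 °C should give the 4′-O-pivalate F8. Magnesium-mediated ortho-formylation (MgCl2, Et3N, paraformaldehyde, MeCN, reflux) occurs only ortho to the single free phenol and should give the 6-formyl pivalate F9. Julia–Kocienski olefination with 5-(isobutylsulfonyl)-1-phenyl-1H-tetrazole (KHMDS in excess, DME, −60 °C → rt) should give the (E)-6-alkenyl pivalate F10. K2CO3/MeOH then removes the pivalate to give 21.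

**Further compounds**

F1 | step 6 | 4-allyl 2-tert-butyl 8-(benzyloxy)-5-oxo-4,5-dihydro-1-benzoxepine-2,4-dicarboxylate | CC(C)(C)OC(=O)C1=CC(C(=O)OCC=C)C(=O)c2ccc(OCc3ccccc3)cc2O1
F2 | step 6 | tert-butyl 8-(benzyloxy)-5-oxo-4,5-dihydro-1-benzoxepine-2-carboxylate | CC(C)(C)OC(=O)C1=CCC(=O)c2ccc(OCc3ccccc3)cc2O1
F3 | step 6 | 4-methoxy-2,6-bis(methoxymethoxy)benzoic acid | COCOc1cc(OC)cc(OCOC)c1C(=O)O
F4 | step 6 | (1H-imidazol-1-yl)[4-methoxy-2,6-bis(methoxymethoxy)phenyl]methanone | COCOc1cc(OC)cc(OCOC)c1C(=O)n1ccnc1
F5 | step 8 | racemic dihydro acid (rac-13) | COc1cc2oc3c(c(=O)c2c(O)c1)CC(C(=O)O)Oc1cc(OCc2ccccc2)ccc1-3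
F6 | step 8 | 1-phenylethylammonium salt of 13 (one enantiomer of the amine, its configuration not encoded in the SMILES) | COc1cc2oc3c(c(=O)c2c(O)c1)C[C@H](C(=O)[O-])Oc1cc(OCc2ccccc2)ccc1-3.CC([NH3+])c1ccccc1
F7 | step 8 | (S)-dihydro acid (ent-13) | COc1cc2oc3c(c(=O)c2c(O)c1)C[C@@H](C(=O)O)Oc1cc(OCc2ccccc2)ccc1-3
F8 | step 13 | (R)-4′-O-pivalate of 16 | COc1cc2oc3c(c(=O)c2c(O)c1)C[C@H](C(C)(C)O)Oc1cc(OC(=O)C(C)(C)C)ccc1-3
F9 | step 13 | (R)-6-formyl-4′-O-pivalate | COc1cc2oc3c(c(=O)c2c(O)c1C=O)C[C@H](C(C)(C)O)Oc1cc(OC(=O)C(C)(C)C)ccc1-3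
F10 | step 13 | (R)-4′-O-pivaloyl target | COc1cc2oc3c(c(=O)c2c(O)c1/C=C/C(C)C)C[C@H](C(C)(C)O)Oc1cc(OC(=O)C(C)(C)C)ccc1-3
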